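**Strategy.** The flavonol is cut at both bonds of its C4 carbonyl, C4a–C4 (to ring A) and C4–C3 (to the oxygen-bearing carbon of ring C). A palladium-catalysed carbonylative α-arylation exploits exactly this feature: in one operation it joins an ortho-oxygenated aryl iodide (ring A), carbon monoxide (C4) and an α-benzyloxy aryl ketone (C3, C2, ring B) to the full 1,3-diketone, closing no ring. The precursors are 1-iodo-2,4-bis(methoxymethoxy)benzene, whose two phenols are masked alike so that no selective protection is needed, and 2-(benzyloxy)-1-(3,4-dimethoxyphenyl)ethanone. Acid then frees O1 and the 7-OH and closes ring C, hydrogenolysis frees the 3-OH, and the prenyl ether is made last.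

Key step: step 4

Remark on the chemistry: the target has no stereocentre; C2 of dione 10 is formed racemic and is erased when ring C aromatises, so 10 and 11 carry no stereodescriptor.

Step 1
Reactants: 1 4-iodobenzene-1,3-diol
Product: 2 1-iodo-2,4-bis(methoxymethoxy)benzene
Conditions: MOMCl (2.6 equiv), i-Pr2NEt (3 equiv), CH2Cl2, 0 °C to rt
Reagents that add atoms: chloromethyl methyl ether, COCCl
Why: Williamson-type O-alkylation of both phenols by the very reactive α-chloro ether is exhaustive, so no regiochemical question arises, and the aryl iodide is inert to the amine base.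

Step 2
Reactants: 3 2-(benzyloxy)acetyl chloride
Product: 4 2-(benzyloxy)-N-methoxy-N-methylacetamide
Conditions: MeNHOMe·HCl (1.1 equiv), Et3N (2.2 equiv), CH2Cl2, 0 °C to rt
Reagents that add atoms: N,O-dimethylhydroxylamine hydrochloride, CNOC.Cl
Why: Schotten–Baumann-type N-acylation of the hydroxylamine by the acid chloride should give the Weinreb amide cleanly, the benzyl ether being inert.

Step 3
Reactants: 4 2-(benzyloxy)-N-methoxy-N-methylacetamide; 5 4-bromo-1,2-dimethoxybenzene
Product: 7 2-(benzyloxy)-1-(3,4-dimethoxyphenyl)ethanone, via (3,4-dimethoxyphenyl)magnesium bromide 6 (not isolated)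
Conditions: Mg, I2 (cat.), THF, reflux; then 4, THF, 0 °C to rt; 1 M HCl quench
Reagents that add atoms: none
Why: Weinreb ketone synthesis, in which the aryl Grignard reagent adds only once because magnesium chelation by the N-methoxy group holds the addition stage until the acidic quench, so no tertiary alcohol should form.

Step 4
Reactants: 2 1-iodo-2,4-bis(methoxymethoxy)benzene; 7 2-(benzyloxy)-1-(3,4-dimethoxyphenyl)ethanone; 8 carbon monoxide
Product: 10 2-(benzyloxy)-1-[2,4-bis(methoxymethoxy)phenyl]-3-(3,4-dimethoxyphenyl)propane-1,3-dione (racemic at C2), via chloromagnesium Z-enolate 9 (not isolated)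
Conditions: Pd(dba)2 (5 mol%), Xantphos (5 mol%), CO (1 atm), MgCl2 (1.5 equiv), Et3N (3 equiv), 1,4-dioxane, 80 °C; dilute HCl work-up
Reagents that add atoms: none
Why: Zerovalent palladium carrying the wide-bite-angle diphosphine Xantphos inserts into the C–I bond of 2, CO (8) undergoes migratory insertion to give an aroylpalladium iodide, and the chelated magnesium enolate 9, formed reversibly by soft enolisation of 7 with MgCl2/Et3N, displaces iodide and is released by reductive elimination through carbon, which forms C4a–C4 and C4–C3 and returns zerovalent palladium. The closest known reaction type is the palladium-catalysed carbonylative α-arylation of aryl alkyl ketones with aryl iodides to give 1,3-diketones. No ring is closed, and the one new stereocentre (C2 of the dione) is formed racemic, is configurationally labile and vanishes in step 5, so it needs no control. The step needs carbonylative over direct α-arylation, which the CO atmosphere, the diphosphine and the electron-rich aryl group (fast CO insertion) should secure, and C- over O-acylation, which the magnesium-chelated enolate favours. Double acylation is blocked because 10 is held as its unreactive magnesium diketonate until work-up, and both phenols are acetal-protected so that no phenoxide can intercept the aroylpalladium species as an ester.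

Step 5
Reactants: 10 2-(benzyloxy)-1-[2,4-bis(methoxymethoxy)phenyl]-3-(3,4-dimethoxyphenyl)propane-1,3-dione
Product: 12 3-(benzyloxy)-2-(3,4-dimethoxyphenyl)-7-hydroxy-4H-chromen-4-one, via free-phenol diketone 11 (not isolated)
Conditions: 3 M HCl in MeOH, 60 °C
Reagents that add atoms: none
Why: Acid-catalysed acetal methanolysis frees both phenols, and the 2-hydroxyl of 11 then condenses with the dimethoxyphenyl ketone carbonyl with loss of water (6-exo-trig addition, then dehydration), the standard cyclodehydration of 1-(2-hydroxyphenyl)-1,3-diketones to flavones, which the benzyl and methyl ethers should survive.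

Step 6
Reactants: 12 3-(benzyloxy)-2-(3,4-dimethoxyphenyl)-7-hydroxy-4H-chromen-4-one
Product: 13 2-(3,4-dimethoxyphenyl)-3,7-dihydroxy-4H-chromen-4-one
Conditions: H2 (1 atm), Pd/C (10 wt%), THF/MeOH, rt
Reagents that add atoms: none
Why: Heterogeneous catalytic hydrogenolysis of the O-benzyl bond, under which the tetrasubstituted vinylogous-ester C2=C3 bond of the chromone and the aryl methyl ethers should not be reduced.

Step 7
Reactants: 13 2-(3,4-dimethoxyphenyl)-3,7-dihydroxy-4H-chromen-4-one; 14 1-bromo-3-methylbut-2-ene
Product: 15 2-(3,4-dimethoxyphenyl)-3-hydroxy-7-[(3-methylbut-2-en-1-yl)oxy]-4H-chromen-4-one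
Conditions: KHCO3 (1.5 equiv), 14 (1.1 equiv), DMF, 40 °C
Reagents that add atoms: none
Why: Williamson ether synthesis under acidity control, in which hydrogencarbonate ionises only the 7-OH (a vinylogous carboxylic acid through the C4 carbonyl) while the less acidic 3-OH stays hydrogen-bonded to C4=O, so SN2 attack on the primary allylic bromide should occur at O7.

**Compound list**

1 | 4-iodobenzene-1,3-diol | Oc1ccc(I)c(O)c1 | starting material
2 | 1-iodo-2,4-bis(methoxymethoxy)benzene | COCOc1ccc(I)c(OCOC)c1 | intermediate
3 | 2-(benzyloxy)acetyl chloride | O=C(Cl)COCc1ccccc1 | starting material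
4 | 2-(benzyloxy)-N-methoxy-N-methylacetamide | CON(C)C(=O)COCc1ccccc1 | intermediate
5 | 4-bromo-1,2-dimethoxybenzene | COc1ccc(Br)cc1OC | starting material
6 | (3,4-dimethoxyphenyl)magnesium bromide (formed in the flask in step 3) | COc1ccc([Mg]Br)cc1OC | intermediate
7 | 2-(benzyloxy)-1-(3,4-dimethoxyphenyl)ethanone | COc1ccc(C(=O)COCc2ccccc2)cc1OC | intermediate
8 | carbon monoxide | [C-]#[O+] | starting material
9 | chloromagnesium (Z)-enolate of 7, O–Mg cis to the benzyloxy group (formed in the flask in step 4) | COc1ccc(/C(O[Mg]Cl)=C/OCc2ccccc2)cc1OC | intermediate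
10 | 2-(benzyloxy)-1-[2,4-bis(methoxymethoxy)phenyl]-3-(3,4-dimethoxyphenyl)propane-1,3-dione (racemic at C2) | COCOc1ccc(C(=O)C(OCc2ccccc2)C(=O)c2ccc(OC)c(OC)c2)c(OCOC)c1 | intermediate
11 | 2-(benzyloxy)-1-(2,4-dihydroxyphenyl)-3-(3,4-dimethoxyphenyl)propane-1,3-dione (formed in the flask in step 5) | COc1ccc(C(=O)C(OCc2ccccc2)C(=O)c2ccc(O)cc2O)cc1OC | intermediate
12 | 3-(benzyloxy)-2-(3,4-dimethoxyphenyl)-7-hydroxy-4H-chromen-4-one | COc1ccc(-c2oc3cc(O)ccc3c(=O)c2OCc2ccccc2)cc1OC | intermediate
13 | 2-(3,4-dimethoxyphenyl)-3,7-dihydroxy-4H-chromen-4-one | COc1ccc(-c2oc3cc(O)ccc3c(=O)c2O)cc1OC | intermediate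
14 | 1-bromo-3-methylbut-2-ene | CC(C)=CCBr | starting material
15 | 2-(3,4-dimethoxyphenyl)-3-hydroxy-7-[(3-methylbut-2-en-1-yl)oxy]-4H-chromen-4-one | COc1ccc(-c2oc3cc(OCC=C(C)C)ccc3c(=O)c2O)cc1OC | target

**Total step count:** 7
**Longest linear sequence:** 6 steps (steps 2, 3, 4, 5, 6, 7)

**Steps most likely to fail**

1. Step 4. The coupling may proceed without CO uptake (direct α-arylation), the aroylpalladium species may be lost to hydrolysis or reduction, or turnover may stall because the chelating α-alkoxy enolate binds palladium. The fallback sets out from 2 and 7 and comes back at 10, replacing the catalytic three-component coupling by a stoichiometric crossed Claisen acylation. Iodine–magnesium exchange on 2 (i-PrMgCl·LiCl, THF, −20 °C) and carboxylation with CO2 should give 2,4-bis(methoxymethoxy)benzoic acid F1. Condensation with 1H-benzotriazole (EDC·HCl, CH2Cl2, rt) should give (1H-benzotriazol-1-yl)[2,4-bis(methoxymethoxy)phenyl]methanone F2. Deprotonation of 7 with LiN(SiMe3)2 (2 equiv, THF, −78 °C) and C-acylation by F2 should then give 10.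

2. Step 7. Alkylation may spread over both hydroxyls (3-O- and 3,7-di-O-prenylation) if the acidity difference does not translate into site selectivity. The fallback sets out from 13 and comes back at 15, replacing acidity control by protecting-group differentiation. Acetylation (Ac2O, pyridine, rt) should give 2-(3,4-dimethoxyphenyl)-4-oxo-4H-chromene-3,7-diyl diacetate F3. The most electrophilic aryl ester is removed selectively (PhSH, imidazole, N-methyl-2-pyrrolidone, 0 °C) to give 2-(3,4-dimethoxyphenyl)-7-hydroxy-4-oxo-4H-chromen-3-yl acetate F4. Mitsunobu etherification with 3-methylbut-2-en-1-ol (PPh3, diisopropyl azodicarboxylate, THF, 0 °C to rt) on the only free hydroxyl should give 2-(3,4-dimethoxyphenyl)-7-[(3-methylbut-2-en-1-yl)oxy]-4-oxo-4H-chromen-3-yl acetate F5. Methanolysis (K2CO3, MeOH, rt) then leaves the prenyl ether untouched and should give 15.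

3. Step 5. Acid-catalysed retro-Claisen cleavage of the 2-alkoxy-1,3-diketone by methanol may compete with ring closure, or the sequence may stall before dehydration. The fallback sets out from 10 and comes back at 12, separating the two events and excluding protic nucleophiles. The acetals are cleaved with ZnBr2 and n-PrSH in CH2Cl2 at 0 °C to give the free-phenol diketone 11, which is isolated here. Ring closure with loss of water is then driven by TsOH·H2O (cat.) in toluene at reflux with azeotropic removal of water, to give 12. This fallback makes no compound outside the list (F0).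

**Further compounds**

F1 | step 4 | 2,4-bis(methoxymethoxy)benzoic acid | COCOc1ccc(C(=O)O)c(OCOC)c1
F2 | step 4 | (1H-benzotriazol-1-yl)[2,4-bis(methoxymethoxy)phenyl]methanone | COCOc1ccc(C(=O)n2nnc3ccccc32)c(OCOC)c1
F3 | step 7 | 2-(3,4-dimethoxyphenyl)-4-oxo-4H-chromene-3,7-diyl diacetate | COc1ccc(-c2oc3cc(OC(C)=O)ccc3c(=O)c2OC(C)=O)cc1OC
F4 | step 7 | 2-(3,4-dimethoxyphenyl)-7-hydroxy-4-oxo-4H-chromen-3-yl acetate | COc1ccc(-c2oc3cc(O)ccc3c(=O)c2OC(C)=O)cc1OC
F5 | step 7 | 2-(3,4-dimethoxyphenyl)-7-[(3-methylbut-2-en-1-yl)oxy]-4-oxo-4H-chromen-3-yl acetate | COc1ccc(-c2oc3cc(OCC=C(C)C)ccc3c(=O)c2OC(C)=O)cc1OC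
F0 | step 5 | none | none
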